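Count the target first. By the reactions considered, each turnover of the catalyst gives one target and one by-product and takes up one partner, and partner enters the solution from the gas. So two rates compete, each a fraction of the charge per day: what the gas delivers and what the catalyst turns.

the same everywhere: gas 4.3 mM (held)
- dawn: substrate 9.6 mM; free catalyst 0.1 mol%; temperature 55 °C; run made earlier
- dusk: substrate 110 mM; free catalyst 0.1 mol%; temperature 90 °C; run made earlier
- spring: substrate 26 mM; free catalyst 0.17 mol%; temperature 55 °C; run made earlier
- Thursday's: substrate 26 mM; free catalyst 0.2 mol%; temperature 115 °C; time 3.0 d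
- Friday's: substrate 26 mM; free catalyst 0.1 mol%; temperature 100 °C; time 3.0 d
- Saturday's: substrate 80 mM; free catalyst 0.4 mol%; temperature 60 °C; time 3.0 d
- Tuesday's: substrate 8.0 mM; free catalyst 0.4 mol%; temperature 120 °C; time 3.0 d

| run | time / d | target / % | substrate / % |
|---|---|---|---|
| dawn | 2.08 | 1.0 | 100.5 |
| dawn | 6.00 | 1.1 | 98.5 |
| dawn | 10.0 | 2.9 | 97.6 |
| dawn | 15.0 | 3.7 | 97.4 |
| dawn | 25.0 | 6.6 | 94.6 |
| dawn | 30.0 | 7.5 | 93.0 |
| dusk | 0.333 | 1.4 | 99.0 |
| dusk | 1.04 | 2.7 | 97.0 |
| dusk | 1.67 | 5.1 | 94.7 |
| dusk | 2.50 | 7.0 | 91.3 |
| dusk | 4.00 | 10.0 | 85.3 |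
| dusk | 5.00 | 12.3 | 81.0 |
| spring | 6.00 | 5.5 | 95.1 |
| spring | 12.0 | 10.9 | 89.0 |
| spring | 15.0 | 12.6 | 86.2 |
| spring | 25.0 | 23.1 | 77.2 |
| spring | 30.0 | 25.1 | 74.1 |

(scatter of a reading: 0.5 percentage points)

- percent here means substrate units held: one side product counts as two
- at the start none of partner is dissolved
- reactions considered so far: catalyst intermediate B -> by-product + catalyst intermediate C; substrate + catalyst intermediate A -> catalyst intermediate B; catalyst intermediate C <-> free catalyst + target; substrate + target -> side product; partner + free catalyst <-> catalyst intermediate A; gas <-> partner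

* the flasks by amount of target, in percent of the substrate charged, highest first, at 3.0 d (Thursday's / Friday's / Saturday's / Tuesday's)
* the same order at 12 d (Thursday's / Friday's / Saturday's / Tuesday's)
* the amount of target, in percent of the substrate charged of the flask you put first, at 3.0 d
* the amount of target, in percent of the substrate charged of the flask you put last, at 3.0 d

Read both rates from the dusk run. Its last reading has 12.3% of target. A side product holds two units, one of them a target already made, so the turnovers stand at target plus the missing units divided by two, 15.6% of the charge. Over 5.00 d that gives the delivery, the partner taken up per day, of 3.44 mM d⁻¹, and a pace (turnover frequency) of 31.3 d⁻¹. Whichever rate held dusk back, the other was at least as fast, so you should treat both as floors. The spring run, at 55 °C, gives a pace of 5.00 d⁻¹.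

Now divide by each flask. Delivery over 3.0 d, divided by the charge, pays for 129% of Tuesday's charge and 12.9% of Saturday's. Loading times pace over the same time gives Tuesday's 37.6%, if you trust its higher temperature to offset its smaller charge, and Saturday's 6.00% at spring's pace. On these floors the catalyst turns less of the charge than the gas pays for in both flasks . My own reckoning at 3.0 d therefore puts the turnovers of Tuesday's at 37.6% or above, with the same trust those of Thursday's at 18.8% or above and those of Friday's at 9.39% or above, and those of Saturday's between 6.00% and 12.9%.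

The forecast differs. It gives Thursday's > Tuesday's > Saturday's > Friday's at 3.0 d and Saturday's > Tuesday's > Thursday's > Friday's at 12 d, with 16% (11% to 23%) for the first flask and 6.5% (3% to 10%) for the last, adding: “The top three are close, and the K and temperature assumptions are uncertain.”

The flasks give Tuesday's > Thursday's > Friday's > Saturday's at 3.0 d, from 65.4% down to 8.99%, and Tuesday's > Friday's > Thursday's > Saturday's at 12 d.

    catalyst intermediate B → by-product + catalyst intermediate C (k = 605 h⁻¹, Ea = 97.0 kJ mol⁻¹)
    substrate + catalyst intermediate A → catalyst intermediate B (k = 1760 M⁻¹ h⁻¹, Ea = 72.0 kJ mol⁻¹)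
    catalyst intermediate C ⇌ free catalyst + target (K = 0.0330 M, k = 150 h⁻¹, Ea = 91.0 kJ mol⁻¹, ΔH = −89.0 kJ mol⁻¹)
    substrate + target → side product (k = 0.108 M⁻¹ h⁻¹, Ea = 101 kJ mol⁻¹)
    partner + free catalyst ⇌ catalyst intermediate A (K = 96.0 M⁻¹, k = 19000 M⁻¹ h⁻¹, Ea = 68.0 kJ mol⁻¹, ΔH = 16.0 kJ mol⁻¹)
    gas ⇌ partner, rate k6*(csat - [partner]) (kL = 0.0376 h⁻¹)
    (constants at 100 °C)

At 3.0 d Saturday's flask holds 7.26 mM of by-product against 5.68 mM in Tuesday's, though its charge is ten times larger. Put the delivery to use on Friday's recipe: 3.44 mM d⁻¹ over 3.0 d pays for 39.7% of its charge. With free catalyst raised from 0.1 mol% to 0.4 mol%, that flask gives 34.0% of target.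

(The numbers in the tables stem from a simulated flask with constants of no real substance.)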